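At early times in Monday's flask I looked at where the reacted starting material had gone, with these flasks, readings and questions before me.

| setting | Monday's | Thursday's | flask |
|---|---|---|---|
| starting material | 0.20 M | 0.20 M | 0.20 M |
| second substrate | 1 equiv | 1 equiv | 1.00 equiv |
| third substrate | 1 equiv | 2 equiv | 1.00 equiv |
| solid reagent | 3 equiv | 3 equiv | 3.00 equiv |
| temperature | 70 °C | 76 °C | 70 °C |
| remark | the very flask that is asked about, followed so far | run made earlier |  |
| time |  |  | 4.0 d |

- Monday's (time / d: target / %, starting material / %): 0.500: 14.0, 63.6; 0.833: 19.1, 37.6; 1.25: 23.2, 20.3; 1.67: 24.7, 9.0; 2.50: 26.8, 1.9; 3.00: 25.1, 0.7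
- Thursday's (time / d: target / %, starting material / %): 0.417: 13.6, 60.3; 0.833: 22.1, 25.0; 1.25: 25.4, 10.8; 1.67: 26.3, 2.9; 2.08: 29.4, 2.1; 2.50: 29.3, 1.3; 3.00: 28.6, 1.9

(standard deviation of a reading: 1 percentage point)

- ash: change nothing and wait 50 h more
- elm: at 4.0 d take out 90% of the target then present, then wait 50 h
- oak: at 4.0 d raise the temperature by 25 K, then wait 50 h
- larch: at 4.0 d add starting material, 50.0% of the amount charged, then wait 50 h

- solid reagent is a solid; its amount is given per volume of the solution
- target that was removed still counts
- at the start none of the solid reagent is in solution
- additions bring no volume worth counting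

1. target, in percent of the starting material first charged, at 4.0 d
2. what to do for the largest gain in target; "none" if nothing gains more than 2 percentage points (ash / elm / oak / larch / none)
3. target present, with what was taken out counted in, in percent of the starting material first charged, after elm
4. target present, with what was taken out counted in, in percent of the starting material first charged, after larch

At 0.500 d on Monday, target made up 38.5% of the reacted starting material. From 1.67 d on, the target share s, meaning target divided by all starting material reacted, averaged 26.6%, lower than at first. I therefore took target to feed an unread form and applied s to the pool of target plus that form.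

With the 0.7% of starting material read at 3.00 d subtracted, the pool gave me 26.4% target now, and ash left that unchanged. Elm removes 23.7%, and I took s of the smaller pool to come back as target, so my total was 43.8%, a gain of 17 percentage points. If the added portion all reacts, larch gives 39.7%, a gain of 13 points. Thursday's hotter flask, which also had more third substrate, showed s = 29.6%. Stretched in a straight line, with the whole difference put down to temperature for want of a cleaner comparison, that made oak worth 13 points. I committed to elm, which gained more in this reckoning.

The weak link was the return from the unread form. Taking target to have averaged 7.00% over Monday's first stretch, and the missing starting material to have passed through it, gave me a rough loss constant of 6.40 d⁻¹, or a half-life of 2.60 h. Thursday's target read 29.4% and later 28.6%, a change of 0.8 points against a scatter of 1 point, over 8.49 of Monday's half-lives, so I read a two-way balance (thermodynamic control), quick against 50 h.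

The forecast differed from my reckoning: 25.5% now, larch as the step, 25.5% after elm and 35% after larch, on the ground that “target is stable, and the plateau comes from selectivity”.

The flask gave 27.4% now. Its best step was elm, gaining 18 points, with 45.3% after elm and 39.4% after larch. The unread form was the isomer of the product:

    starting material + coupling partner ⇌ target (K = 130 M⁻¹, k = 0.480 M⁻¹ h⁻¹, Ea = 65.0 kJ mol⁻¹, ΔH = 7.00 kJ mol⁻¹)
    second substrate + coupling partner → second product (k = 0.580 M⁻¹ h⁻¹, Ea = 78.0 kJ mol⁻¹)
    third substrate + coupling partner → third product (k = 0.0140 M⁻¹ h⁻¹, Ea = 108 kJ mol⁻¹)
    target ⇌ isomer of the product (K = 2.60, k = 0.930 h⁻¹, Ea = 96.0 kJ mol⁻¹, ΔH = −8.00 kJ mol⁻¹)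
    solid reagent ⇌ coupling partner, rate k5*(cs5 - [coupling partner]) while solid is left; crystals form when [coupling partner] > cs5 (solubility = 0.170 M, k = 0.300 h⁻¹)
    (constants at 70 °C)

At 4.00 d, s of the 98.6% held as target and isomer of the product is 26.2%. In the neighbouring flask with 4.00 equiv of second substrate, the solid reagent stood at 0% and 49.5% of the starting material remained at 4.00 d. There, s of the reacted 50.5% gives 13.4%, and that flask held 14.0% target.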